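**Plan**
- Retrosynthesis: cleave the C2 angelate and the C6 trimethoxybenzoate, then take the C6 carbinol back to a C6 ketone (reduction directed by the C4 hydroxyl).
- Key cut: the C1–C5 bond. C6 (oxygenated) is bonded to ring-fusion C5, and C5 sits between the oxygenated carbons C4 and C6, so the β-hydroxy ketone (C4–OH, C6=O) is the product of a 1,2-shift of C1 from C6 to C5 in a trans-decalin cis-5,6-diol 5-mesylate. In that shift the cyclohexane C1–C6 contracts to the cyclopentane C1–C5 while the cyclohexene (C6–C10, C1) expands to the cycloheptene.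
- The decalin comes from RCM (C8=C9) of a C1-allyl/C6-methallyl cyclohexane; C5–OH and C4–OH from the C4=C5 alkene (singlet-oxygen ene reaction, epoxidation, hydride opening); C6 carbinol from a methallyl Grignard addition; isopropyl by conjugate addition.
- Forward order: ring A (from 2-methylcyclohexane-1,3-dione), then ring B by RCM, then both rings resized in one step, then reduction and the two esters.
- Stereochemistry: C1 and C2 from one enantioselective yeast desymmetrization; C6–OH (transient), C5–O and C4–O relayed by substrate control to the face opposite the C1 methyl; C5 by inversion in the shift; C6 by intramolecular hydride delivery.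

Key step: step 10

Remark: the C2 ester is read as the (Z)-2-methylbut-2-enoate (angelate) and the ring fusion as cis (C1–CH3 and C5–H on the same face), as the SMILES states; ring carbons of all intermediates carry the daucane labels C1–C10 of the target, "α" meaning the face opposite to the C1 methyl.

**Step 1**
Reactants: 1 2-methylcyclohexane-1,3-dione; 2 allyl bromide
Product: 3 2-allyl-2-methylcyclohexane-1,3-dione
Conditions: NaOH (1 M aq.), Bu4NI (cat.), rt
Reagents that add atoms: none
Why: C-alkylation of the stabilized enolate of a 2-substituted cyclic 1,3-dione with an allylic halide in water should favour C- over O-allylation and create the prochiral quaternary carbon (future C1).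

**Step 2**
Reactants: 3 2-allyl-2-methylcyclohexane-1,3-dione
Product: 4 (2S,3S)-2-allyl-3-hydroxy-2-methylcyclohexan-1-one (hydroxyl cis to allyl)
Conditions: baker's yeast (Saccharomyces cerevisiae), sucrose, H2O, 30 °C
Reagents that add atoms: none
Why: Enantiotopic-group-selective microbial ketone reduction (desymmetrization of a prochiral 2,2-disubstituted 1,3-dione) should deliver hydride to one carbonyl from the face anti to the allyl group, setting C2 (S carbinol) and with it the quaternary C1.

**Step 3**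
Reactants: 4 (2S,3S)-2-allyl-3-hydroxy-2-methylcyclohexan-1-one
Product: 5 (2S,3S)-2-allyl-3-[(tert-butyldimethylsilyl)oxy]-2-methylcyclohexan-1-one
Conditions: TBSCl, imidazole, DMF, rt to 40 °C
Reagents that add atoms: tert-butyldimethylsilyl chloride, CC(C)(C)[Si](C)(C)Cl
Why: Standard silyl ether formation gives a non-chelating, bulky group on the α face that later helps to steer reagents to the β face.

**Step 4**
Reactants: 5 (2S,3S)-2-allyl-3-[(tert-butyldimethylsilyl)oxy]-2-methylcyclohexan-1-one
Product: 6 (5S,6S)-6-allyl-5-[(tert-butyldimethylsilyl)oxy]-6-methylcyclohex-2-en-1-one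
Conditions: IBX, DMSO/toluene, 70 °C
Reagents that add atoms: none
Why: IBX-mediated α,β-dehydrogenation of a ketone can only occur toward C5 because the other α-carbon (C1) is quaternary.

**Step 5**
Reactants: 6 (5S,6S)-6-allyl-5-[(tert-butyldimethylsilyl)oxy]-6-methylcyclohex-2-en-1-one; 7 isopropylmagnesium chloride
Product: 9 (5S,6S)-6-allyl-5-[(tert-butyldimethylsilyl)oxy]-3-isopropyl-6-methylcyclohex-2-en-1-one, via trimethylsilyl enol ether 8 (not isolated)
Conditions: i-PrMgCl, CuBr·SMe2 (10 mol %), TMSCl, THF, −78 °C; then IBX·MPO, DMSO, rt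
Reagents that add atoms: none
Why: Copper-catalysed conjugate addition with silyl trapping, followed by Saegusa-type oxidation of the silyl enol ether with the IBX·4-methoxypyridine N-oxide complex, should reinstall the enone with isopropyl on C4; the transient C4 stereocentre is erased.

**Step 6**
Reactants: 9 (5S,6S)-6-allyl-5-[(tert-butyldimethylsilyl)oxy]-3-isopropyl-6-methylcyclohex-2-en-1-one; 10 (2-methylallyl)magnesium chloride
Product: 11 (1R,5S,6S)-6-allyl-5-[(tert-butyldimethylsilyl)oxy]-3-isopropyl-6-methyl-1-(2-methylallyl)cyclohex-2-en-1-ol (OH cis to allyl and OTBS)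
Conditions: THF, −78 °C; aq. NH4Cl
Reagents that add atoms: none
Why: 1,2-Addition of an allylic Grignard reagent to the enone carbonyl should occur from the β face, which carries only the C1 methyl, anti to the C1 allyl and C2 silyloxy groups, placing the C6 hydroxyl α.

**Step 7**
Reactants: 11 (1R,5S,6S)-6-allyl-5-[(tert-butyldimethylsilyl)oxy]-3-isopropyl-6-methyl-1-(2-methylallyl)cyclohex-2-en-1-ol
Product: 13 4-allyl-5-[(tert-butyldimethylsilyl)oxy]-1-isopropyl-4-methyl-3-(2-methylallyl)-7-oxabicyclo[4.1.0]heptane-2,3-diol (C3–C4 epoxide oxygen, C5–OH, C6–OH and OTBS all α), via allylic hydroperoxide 12 (not isolated)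
Conditions: O2, hν (visible), tetraphenylporphyrin (cat.), CH2Cl2, −20 °C; then Ti(OiPr)4 (10 mol %), 4 Å MS, −20 °C to rt
Reagents that add atoms: dioxygen, O=O
Why: Hydroxyl-directed Schenck ene reaction of the only trisubstituted alkene (oxygen to C5 syn to the C6 hydroxyl, hydrogen taken from C3 on the doubly substituted side) followed by titanium-catalysed oxygen transfer from the allylic hydroperoxide to the new C3=C4 alkene, syn to the C5 oxygen, should place both new C–O bonds on the α face.

**Step 8**
Reactants: 13 monocyclic epoxy diol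
Product: 14 2,3-epoxy-4-[(tert-butyldimethylsilyl)oxy]-2-isopropyl-4a,7-dimethyl-1,2,3,4,4a,5,8,8a-octahydronaphthalene-1,8a-diol (trans-fused; epoxide oxygen, both hydroxyls and OTBS on the face opposite to the 4a-methyl)
Conditions: Grubbs second-generation catalyst (5 mol %), CH2Cl2, 40 °C
Reagents that add atoms: none
Why: Ring-closing metathesis of the trans-diequatorial allyl and 2-methylallyl groups should close the cyclohexene with the trisubstituted C8=C9 alkene and fix the trans-decalin.

**Step 9**
Reactants: 14 trans-fused epoxy diol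
Product: 15 4-[(tert-butyldimethylsilyl)oxy]-2-isopropyl-4a,7-dimethyl-1,2,3,4,4a,5,8,8a-octahydronaphthalene-1,2,8a-triol (trans-fused; C4–OH, C5–OH, C6–OH and C2–OTBS all α, isopropyl β)
Conditions: LiEt3BH, THF, 0 °C to rt; aq. NH4Cl
Reagents that add atoms: none
Why: SN2 hydride opening of the trisubstituted epoxide at the secondary carbon C3 is also the trans-diaxial (Fürst–Plattner) mode, so the C4–O bond is untouched and the tertiary C4 alcohol keeps the α configuration.

**Step 10**
Reactants: 15 trans-decalin triol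
Product: 17 (1R,2S,4S,5S)-2-[(tert-butyldimethylsilyl)oxy]-4-hydroxydauc-8-en-6-one (cis-fused hydroazulenone), via C5 mesylate 16 (not isolated)
Conditions: MsCl, Et3N, CH2Cl2, −40 °C; then Et3Al, −78 to 0 °C; Rochelle salt
Reagents that add atoms: none
Why: Selective mesylation of the only secondary hydroxyl (C5, equatorial) and formation of the aluminium alkoxide at C6 should trigger a pinacol-type (semipinacol) 1,2-shift in which C1 migrates from C6 to C5 with loss of mesylate and C6 becomes the ketone. The closest known reaction type is the organoaluminium- or base-promoted rearrangement of 2-sulfonyloxy alcohols, as used to turn decalin cis-diol monosulfonates into hydroazulenones. No ring is closed by cyclization: the migrating bond is the ring-fusion bond, so the six-membered ring C1–C6 contracts to the cyclopentane C1–C5 (C6 expelled) and the cyclohexene expands to the cycloheptene (C5 inserted). The new stereocentre C5 is set by inversion: the α-equatorial C5–O bond is antiperiplanar to C6–C1 in the trans-decalin chair, so C1 enters from the β side of C5 with retention at C1 and H5 ends cis to the C1 methyl; C4 and C2 are untouched. The step needs migration of C1 (driven by the C6 alkoxide) over migration of C3 (driven by the C4 alkoxide, bond C4–C3 also antiperiplanar); the higher migratory aptitude of the quaternary C1 over the CH2 group C3 and relief of strain at the congested C1–C6 bond should secure this. The chelated aluminium aldolate formed at low temperature should protect the β-hydroxy ketone against retro-aldol cleavage and C5 epimerization.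

**Step 11**
Reactants: 17 (1R,2S,4S,5S)-2-[(tert-butyldimethylsilyl)oxy]-4-hydroxydauc-8-en-6-one
Product: 18 (1R,2S,4S,5R,6R)-2-[(tert-butyldimethylsilyl)oxy]dauc-8-ene-4,6-diol
Conditions: Me4NBH(OAc)3, MeCN/AcOH, −30 °C
Reagents that add atoms: none
Why: Evans–Saksena reduction: the C4 alkoxyborohydride should deliver hydride intramolecularly to the α face of the C6 carbonyl through a six-membered transition state, giving the 1,3-anti diol with the C6 hydroxyl β.

**Step 12**
Reactants: 18 (1R,2S,4S,5R,6R)-2-[(tert-butyldimethylsilyl)oxy]dauc-8-ene-4,6-diol; 19 3,4,5-trimethoxybenzoyl chloride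
Product: 20 (1R,2S,4S,5R,6R)-2-[(tert-butyldimethylsilyl)oxy]-4-hydroxydauc-8-en-6-yl 3,4,5-trimethoxybenzoate
Conditions: Et3N, DMAP (cat.), CH2Cl2, 0 °C to rt
Reagents that add atoms: none
Why: Nucleophile-catalysed acylation should take place only at the secondary C6 hydroxyl, the tertiary C4 hydroxyl being unreactive.

**Step 13**
Reactants: 20 C6 trimethoxybenzoate silyl ether
Product: 21 (1R,2S,4S,5R,6R)-2,4-dihydroxydauc-8-en-6-yl 3,4,5-trimethoxybenzoate
Conditions: HF·pyridine, pyridine, THF, 0 °C to rt
Reagents that add atoms: none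
Why: Fluoride-mediated cleavage of the silyl ether under buffered, non-basic conditions should leave the aryl ester, the tertiary alcohol and the alkene untouched.

**Step 14**
Reactants: 21 (1R,2S,4S,5R,6R)-2,4-dihydroxydauc-8-en-6-yl 3,4,5-trimethoxybenzoate; 22 angelic acid
Product: 24 (1R,2S,4S,5R,6R)-2-[(Z)-2-methylbut-2-enoyloxy]-4-hydroxydauc-8-en-6-yl 3,4,5-trimethoxybenzoate (target), via mixed anhydride 23 (not isolated)
Conditions: 22, 2,4,6-trichlorobenzoyl chloride, Et3N, toluene, rt; then 21, toluene, 80 °C (no DMAP)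
Reagents that add atoms: none
Why: Yamaguchi esterification through the mixed anhydride, run without a nucleophilic catalyst, should acylate the secondary C2 hydroxyl (tertiary C4–OH inert) while keeping the Z geometry of the angelate.

**Compound list**
1 | 2-methylcyclohexane-1,3-dione | CC1C(=O)CCCC1=O | starting material
2 | allyl bromide | C=CCBr | starting material
3 | 2-allyl-2-methylcyclohexane-1,3-dione | C=CCC1(C)C(=O)CCCC1=O | intermediate
4 | (2S,3S)-2-allyl-3-hydroxy-2-methylcyclohexan-1-one | O=C1CCC[C@H](O)[C@]1(C)CC=C | intermediate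
5 | (2S,3S)-2-allyl-3-[(tert-butyldimethylsilyl)oxy]-2-methylcyclohexan-1-one | O=C1CCC[C@H](O[Si](C)(C)C(C)(C)C)[C@]1(C)CC=C | intermediate
6 | (5S,6S)-6-allyl-5-[(tert-butyldimethylsilyl)oxy]-6-methylcyclohex-2-en-1-one | O=C1C=CC[C@H](O[Si](C)(C)C(C)(C)C)[C@]1(C)CC=C | intermediate
7 | isopropylmagnesium chloride | CC(C)[Mg]Cl | starting material
8 | 6-allyl-5-[(tert-butyldimethylsilyl)oxy]-3-isopropyl-6-methyl-1-[(trimethylsilyl)oxy]cyclohex-1-ene (C5, C6 as in 6; both C3 epimers) | C[Si](C)(C)OC1=CC(C(C)C)C[C@H](O[Si](C)(C)C(C)(C)C)[C@]1(C)CC=C | intermediate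
9 | (5S,6S)-6-allyl-5-[(tert-butyldimethylsilyl)oxy]-3-isopropyl-6-methylcyclohex-2-en-1-one | O=C1C=C(C(C)C)C[C@H](O[Si](C)(C)C(C)(C)C)[C@]1(C)CC=C | intermediate
10 | (2-methylallyl)magnesium chloride | CC(=C)C[Mg]Cl | starting material
11 | (1R,5S,6S)-6-allyl-5-[(tert-butyldimethylsilyl)oxy]-3-isopropyl-6-methyl-1-(2-methylallyl)cyclohex-2-en-1-ol | O[C@]1(CC(C)=C)C=C(C(C)C)C[C@H](O[Si](C)(C)C(C)(C)C)[C@]1(C)CC=C | intermediate
12 | 6-allyl-5-[(tert-butyldimethylsilyl)oxy]-2-hydroperoxy-3-isopropyl-6-methyl-1-(2-methylallyl)cyclohex-3-en-1-ol (OOH cis to the tertiary OH) | O[C@]1(CC(C)=C)[C@H](OO)C(C(C)C)=C[C@H](O[Si](C)(C)C(C)(C)C)[C@]1(C)CC=C | intermediate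
13 | 4-allyl-5-[(tert-butyldimethylsilyl)oxy]-1-isopropyl-4-methyl-3-(2-methylallyl)-7-oxabicyclo[4.1.0]heptane-2,3-diol (all oxygens α) | O[C@]1(CC(C)=C)[C@H](O)[C@]2(C(C)C)O[C@@H]2[C@H](O[Si](C)(C)C(C)(C)C)[C@]1(C)CC=C | intermediate
14 | 2,3-epoxy-4-[(tert-butyldimethylsilyl)oxy]-2-isopropyl-4a,7-dimethyl-1,2,3,4,4a,5,8,8a-octahydronaphthalene-1,8a-diol (trans-fused, all oxygens α) | CC1=CC[C@@]2(C)[C@@H](O[Si](C)(C)C(C)(C)C)[C@H]3O[C@@]3(C(C)C)[C@@H](O)[C@]2(O)C1 | intermediate
15 | 4-[(tert-butyldimethylsilyl)oxy]-2-isopropyl-4a,7-dimethyl-1,2,3,4,4a,5,8,8a-octahydronaphthalene-1,2,8a-triol (trans-fused, all oxygens α) | CC1=CC[C@@]2(C)[C@@H](O[Si](C)(C)C(C)(C)C)C[C@](O)(C(C)C)[C@@H](O)[C@]2(O)C1 | intermediate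
16 | 1-methanesulfonate (C5 mesylate) of 15 | CC1=CC[C@@]2(C)[C@@H](O[Si](C)(C)C(C)(C)C)C[C@](O)(C(C)C)[C@@H](OS(C)(=O)=O)[C@]2(O)C1 | intermediate
17 | (1R,2S,4S,5S)-2-[(tert-butyldimethylsilyl)oxy]-4-hydroxydauc-8-en-6-one | CC(C)(C)[Si](C)(C)O[C@H]1C[C@](O)(C(C)C)[C@H]2C(=O)CC(C)=CC[C@@]12C | intermediate
18 | (1R,2S,4S,5R,6R)-2-[(tert-butyldimethylsilyl)oxy]dauc-8-ene-4,6-diol | CC(C)(C)[Si](C)(C)O[C@H]1C[C@](O)(C(C)C)[C@H]2[C@H](O)CC(C)=CC[C@@]12C | intermediate
19 | 3,4,5-trimethoxybenzoyl chloride | COc1cc(C(=O)Cl)cc(OC)c1OC | starting material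
20 | (1R,2S,4S,5R,6R)-2-[(tert-butyldimethylsilyl)oxy]-4-hydroxydauc-8-en-6-yl 3,4,5-trimethoxybenzoate | CC(C)(C)[Si](C)(C)O[C@H]1C[C@](O)(C(C)C)[C@H]2[C@H](OC(=O)c3cc(OC)c(OC)c(OC)c3)CC(C)=CC[C@@]12C | intermediate
21 | (1R,2S,4S,5R,6R)-2,4-dihydroxydauc-8-en-6-yl 3,4,5-trimethoxybenzoate | O[C@H]1C[C@](O)(C(C)C)[C@H]2[C@H](OC(=O)c3cc(OC)c(OC)c(OC)c3)CC(C)=CC[C@@]12C | intermediate
22 | angelic acid, (Z)-2-methylbut-2-enoic acid | C/C=C(/C)C(=O)O | starting material
23 | angelic 2,4,6-trichlorobenzoic anhydride | C/C=C(/C)C(=O)OC(=O)c1c(Cl)cc(Cl)cc1Cl | intermediate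
24 | (1R,2S,4S,5R,6R)-2-[(Z)-2-methylbut-2-enoyloxy]-4-hydroxydauc-8-en-6-yl 3,4,5-trimethoxybenzoate | C/C=C(/C)C(=O)O[C@H]1C[C@](O)(C(C)C)[C@H]2[C@H](OC(=O)c3cc(OC)c(OC)c(OC)c3)CC(C)=CC[C@@]12C | target

**Step count and risks**
Total step count: 14. Longest linear sequence: 14 steps (1 to 24).

Step 10 (most likely to fail). What may go wrong: the C4 alkoxide may drive the competing shift of C3 to C5, contracting the ring the wrong way, or the β-hydroxy ketone may undergo retro-aldol cleavage. The fallback masks the C4 hydroxyl before the shift. It sets out from 14: the 5,6-diol would be tied as the isopropylidene acetal F1 (2,2-dimethoxypropane, PPTS), the epoxide opened with LiEt3BH to the C4 tertiary alcohol F2, and this silylated (TBSOTf, 2,6-lutidine) to the bis-silyl ether F3. Acetal hydrolysis (aq. AcOH) would give the 5,6-diol F4, whose C5 mesylate F5 (MsCl, Et3N) has only the C6 hydroxyl free, so Et3Al can only trigger the C1 shift and should give the bis-silylated hydroazulenone F6. HF·pyridine would free both hydroxyls (dihydroxy ketone F7), Me4NBH(OAc)3 would give the 2,4,6-triol F8, and acylation with one equivalent of 19 at the less hindered C6 hydroxyl (the C2 hydroxyl is neopentylic) would come back to the route at 21.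

Step 7. What may go wrong: poor site or face selectivity in the ene reaction next to the silyloxy group, or Hock-type cleavage of the β-hydroxy hydroperoxide before oxygen transfer. The fallback avoids singlet oxygen. It sets out from 11: hydroxyl-directed epoxidation (VO(acac)2, t-BuOOH) would give the syn 4,5-epoxy alcohol F9, and lithium diethylamide would isomerize the epoxide to the allylic alcohol by syn-elimination of a C3 proton, giving the cis-5,6-diol with the C3=C4 alkene F10. A second vanadium-catalysed directed epoxidation would come back to the route at 13.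

Step 6. What may go wrong: insufficient facial discrimination, because the very fast allylmagnesium addition is weakly substrate-controlled, giving the C6 epimer that leads to the wrong C4/C5 series. The fallback replaces substrate control by reagent control: it sets out from 9 and uses a catalytic asymmetric allylboration (2-methylallyl diisopropoxyborane, 3,3′-dibromo-BINOL of the matching hand, closed six-membered transition state) to deliver the methallyl group to the β face, coming back to the route at 11 without a new compound.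

**Further compounds**
F1 | step 10 | 5,6-O-isopropylidene acetal of 14 | CC1=CC[C@@]2(C)[C@@H](O[Si](C)(C)C(C)(C)C)[C@H]3O[C@@]3(C(C)C)[C@H]4OC(C)(C)O[C@@]24C1
F2 | step 10 | C4 tertiary alcohol, 5,6-acetonide | CC1=CC[C@@]2(C)[C@@H](O[Si](C)(C)C(C)(C)C)C[C@](O)(C(C)C)[C@H]3OC(C)(C)O[C@@]23C1
F3 | step 10 | C2,C4-bis(tert-butyldimethylsilyl) ether, 5,6-acetonide | CC1=CC[C@@]2(C)[C@@H](O[Si](C)(C)C(C)(C)C)C[C@](O[Si](C)(C)C(C)(C)C)(C(C)C)[C@H]3OC(C)(C)O[C@@]23C1
F4 | step 10 | C2,C4-bis(tert-butyldimethylsilyl) ether 5,6-diol | CC1=CC[C@@]2(C)[C@@H](O[Si](C)(C)C(C)(C)C)C[C@](O[Si](C)(C)C(C)(C)C)(C(C)C)[C@@H](O)[C@]2(O)C1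
F5 | step 10 | C5 mesylate of F4 | CC1=CC[C@@]2(C)[C@@H](O[Si](C)(C)C(C)(C)C)C[C@](O[Si](C)(C)C(C)(C)C)(C(C)C)[C@@H](OS(C)(=O)=O)[C@]2(O)C1
F6 | step 10 | (1R,2S,4S,5S)-2,4-bis[(tert-butyldimethylsilyl)oxy]dauc-8-en-6-one | CC(C)(C)[Si](C)(C)O[C@H]1C[C@](O[Si](C)(C)C(C)(C)C)(C(C)C)[C@H]2C(=O)CC(C)=CC[C@@]12C
F7 | step 10 | (1R,2S,4S,5S)-2,4-dihydroxydauc-8-en-6-one | O[C@H]1C[C@](O)(C(C)C)[C@H]2C(=O)CC(C)=CC[C@@]12C
F8 | step 10 | (1R,2S,4S,5R,6R)-dauc-8-ene-2,4,6-triol | O[C@H]1C[C@](O)(C(C)C)[C@H]2[C@H](O)CC(C)=CC[C@@]12C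
F9 | step 7 | syn 4,5-epoxy alcohol of 11 | O[C@]1(CC(C)=C)[C@@H]2O[C@]2(C(C)C)C[C@H](O[Si](C)(C)C(C)(C)C)[C@]1(C)CC=C
F10 | step 7 | cis-5,6-diol with C3=C4 alkene | O[C@]1(CC(C)=C)[C@H](O)C(C(C)C)=C[C@H](O[Si](C)(C)C(C)(C)C)[C@]1(C)CC=C
F0 | step 6 | none | none
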